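(All runs were generated by integration on assumed constants, noise included.)

What is slow in the blue run is the solid, and I want to know how long a charge of it stays in the flask.

| setting | grey | blue | Tuesday's | Wednesday's | Saturday's | Sunday's | Thursday's |
|---|---|---|---|---|---|---|---|
| solid substrate | 9.1 × 10⁻⁴ M | 0.078 M | 0.0012 M | 0.0040 M | 0.012 M | 0.030 M | 0.10 M |
| reagent | 0.11 M | 0.11 M | 0.110 M | 0.110 M | 0.110 M | 0.110 M | 0.110 M |
| remark | run made earlier | run made earlier |  |  |  |  |  |
| time |  |  | 2.5 d | 2.5 d | 2.5 d | 2.5 d | 2.5 d |

- grey (time / h: target / %, solid substrate / %): 1.50: 10, 0; 5.00: 27, 1; 8.00: 38, 2; 12.0: 48, 0; 20.0: 70, 1; 25.0: 80, 1; 30.0: 80, 0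
- blue (time / h: target / %, solid substrate / %): 2.50: 1, 82; 4.00: 6, 79; 6.00: 0, 72; 8.00: 5, 69; 12.0: 4, 64; 20.0: 10, 42; 30.0: 15, 25

(standard deviation of a reading: 1.5 percentage points)

- in percentages every species weighs as the solid substrate in it: one side product A or side product B counts as two
- as a solid, counted per litre of solution: solid substrate
- the earlier runs were read with a standard deviation of 1.5 percentage points
- candidate steps: solid substrate <-> dissolved substrate; dissolved substrate + reagent -> target; solid substrate + target -> side product B; 2 dissolved substrate -> side product A
- at the start none of the solid substrate is in solution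
- "hardly changes" means that all values lie within two and a half points (for a concentration: within two and a half percent of the largest)

1. [target] at the end for Tuesday's, Wednesday's, Saturday's, Sunday's, Thursday's, in this order
2. the course of these numbers from the first flask to the last (hardly changes / rises, then falls / rises all the way / falls all the way / falls, then rises)

Between 4.00 h and 30.0 h the blue run loses solid at 0.00162 M/h, and I carry this clearing rate, the solid lost per litre and hour while solid stands. A charge divided by it is a solid lifetime: 18.5 h for Sunday's flask, 2.57 d for Thursday's.

But the blue run loses solid faster at the start, which takes 6.11 h off Thursday's lifetime. Does that matter? The grey run, whose solid reads zero within scatter, is pseudo-first-order in dissolved substrate: 70% at 20.0 h gives 0.0602 /h. Thursday's time after the solid is then 4.38 h at most, shorter than the 16.6 h that 0.0602 /h asks for.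

Next objection. The blue run reads 0.0140 M of solid gone by 2.50 h, which I take as dissolved, so 0.0602 /h promises 8.45 × 10⁻⁴ M/h of target, yet it reads 3.90 × 10⁻⁴ M/h, less than promised. So I take it that solid consumes target, at a gap of 4.55 × 10⁻⁴ M/h in the blue run.

Saturday's charge lies under 0.0140 M, so for the dilute flasks I reckon 0.00117 M, 0.00389 M and 0.0117 M. Sunday's flask, with its time after the solid, gives 0.0275 M at first. Going round again, I scale the gap by solid times target over the lifetime, which costs 0.00200 M of target and as much solid, leaving 0.0239 M. Thursday's flask at the blue pace gives 0.0234 M, but with more solid against the target I scale it down to 0.0183 M. My row rises, then falls.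

The forecast says 9.800 × 10⁻⁴ M, 0.0025 M, 0.005 M, 0.009 M, 0.021 M, so rises all the way, with the solid's loss put “rather than side product B, which looks minor”.

The flasks give 0.00116 M, 0.00380 M, 0.0109 M, 0.0240 M, 0.0168 M: rises, then falls.

    solid substrate ⇌ dissolved substrate, rate k1*(cs1 - [dissolved substrate]) while solid is left; crystals form when [dissolved substrate] > cs1 (solubility = 20.0 mM, k = 0.330 /h)
    dissolved substrate + reagent → target (k = 0.530 /M/h)
    solid substrate + target → side product B (k = 2.20 /M/h)
    2 dissolved substrate → side product A (k = 0.260 /M/h)

Thursday's solid lifetime of 2.57 d lies just beyond the 2.5 d of the run, and at the end that flask holds 1.15% of its solid, with 55.8% as side product B and 16.8% as target. Sunday's lifetime of 18.5 h is shorter than the 1.25 d of its halfway point, where that flask shows 0% solid, and from there to the end side product B stays at 4.94% while target climbs from 63.0% to 80.1%.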